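**Plan**

- Feature used: in ring A, C8a is para to the C6 methoxy group. With O1 deleted from ring C the skeleton is a 2-aryl-3-oxyindan-1-one, whose aryl carbon (future C8a) is a strong migrating group and whose α-carbon (future C3) can settle trans to the C4 oxygen.
- Cuts, in order: O1–C2 (chroman ether back to phenol + primary alcohol, i.e. the reduced lactone); C8a–O1 and O1–C2 together (oxygen taken out of the lactone, giving the indanone); C4–O; C3–C1′ (indanone + aryl bromide).
- Forward: ring B bromide from 2,3-dimethoxyphenol via the quinone; ring A indanone by Friedel–Crafts closure; Pd α-arylation joins them; dehydrogenation, conjugate borylation–oxidation and silylation follow.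
- The five-membered ketone is then enlarged to the six-membered aryl lactone, the lactone is reduced, and ring C is reclosed at O1–C2 by Mitsunobu etherification; desilylation and hydrogenolysis finish.
- Stereochemistry: C4 (R) from ligand-controlled copper-catalysed boryl addition to the indenone, oxidised with retention; C3 (S) from equilibration of the α-aryl ketone to trans; neither centre is touched afterwards.

Key step: step 10

Remarks: Ar = 2,5-bis(benzyloxy)-3,4-dimethoxyphenyl. Compounds 1 and 4 are taken as commercial. The facial sense of the copper catalyst on this α-aryl indenone cannot be predicted with confidence, so it is assumed that the hand of the Josiphos ligand in step 8 is fixed in a trial run so that boron enters as (3R).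

**Route**

Step 1
Reactants: 1 3-(4-hydroxy-3-methoxyphenyl)propanoic acid
Product: 2 6-hydroxy-5-methoxyindan-1-one
Conditions: MeSO3H, 90 °C
Reagents that add atoms: none
Why: Intramolecular Friedel–Crafts acylation; of the two positions ortho to the side chain, the one para to OMe is the more activated and less hindered, so the carbonyl ends on the ring carbon para to the methoxy group.

Step 2
Reactants: 2 6-hydroxy-5-methoxyindan-1-one
Product: 3 6-(benzyloxy)-5-methoxyindan-1-one
Conditions: BnBr, K2CO3, DMF, rt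
Reagents that add atoms: benzyl bromide BrCc1ccccc1
Why: Williamson ether synthesis; carbonate deprotonates only the phenol, so O-benzylation should not be accompanied by α-alkylation of the ketone.

Step 3
Reactants: 4 2,3-dimethoxyphenol
Product: 5 2,3-dimethoxy-1,4-benzoquinone
Conditions: Fremy's salt (2.2 equiv), KH2PO4 aq, acetone/H2O, rt
Reagents that add atoms: potassium nitrosodisulfonate [O]N(S(=O)(=O)[O-])S(=O)(=O)[O-].[K+].[K+]
Why: Teuber oxidation; the nitroxyl radical converts a phenol with a free para position into the p-quinone, the second equivalent delivering the new oxygen at C4.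

Step 4
Reactants: 5 2,3-dimethoxy-1,4-benzoquinone
Product: 7 1,4-bis(benzyloxy)-2,3-dimethoxybenzene, via 2,3-dimethoxyhydroquinone 6 (not isolated)
Conditions: Na2S2O4, Bu4NBr (cat.), THF/H2O, rt; then KOH aq, BnBr, rt
Reagents that add atoms: benzyl bromide BrCc1ccccc1
Why: Reductive alkylation of a quinone; dithionite reduction followed in the same flask by phase-transfer Williamson benzylation keeps the air-sensitive hydroquinone under reducing conditions until both oxygens are capped.

Step 5
Reactants: 7 1,4-bis(benzyloxy)-2,3-dimethoxybenzene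
Product: 8 1,4-bis(benzyloxy)-5-bromo-2,3-dimethoxybenzene
Conditions: NBS (1.0 equiv), MeCN, 0 °C → rt
Reagents that add atoms: N-bromosuccinimide O=C1CCC(=O)N1Br
Why: Electrophilic aromatic bromination; the two free ring positions are equivalent by symmetry and the first bromine slows a second substitution.

Step 6
Reactants: 3 6-(benzyloxy)-5-methoxyindan-1-one, 8 1,4-bis(benzyloxy)-5-bromo-2,3-dimethoxybenzene
Product: 9 rac-2-Ar-6-(benzyloxy)-5-methoxyindan-1-one
Conditions: Pd2(dba)3 (2 mol%), XPhos (5 mol%), NaOtBu, toluene, 80 °C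
Reagents that add atoms: none
Why: Palladium-catalysed α-arylation of a ketone enolate (Buchwald–Hartwig type); the bulky biarylphosphine should allow oxidative addition of the electron-rich ortho-substituted bromide, the product rests as its stabilised enolate and is not arylated twice, and the racemic C2 centre is erased in step 7.

Step 7
Reactants: 9 rac-2-Ar-6-(benzyloxy)-5-methoxyindan-1-one
Product: 11 2-Ar-6-(benzyloxy)-5-methoxy-1H-inden-1-one, via 2-phenylselanyl ketone 10 (not isolated)
Conditions: LiHMDS, THF, −78 °C; PhSeCl; then 30% H2O2, pyridine, CH2Cl2, 0 °C → rt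
Reagents that add atoms: phenylselenyl chloride Cl[Se]c1ccccc1 (selanyl group, kept only in 10)
Why: α-Selenenylation of the enolate followed by selenoxide syn-elimination; the selenoxide on the quaternary C2 can only take a hydrogen from C3, so the C2=C3 double bond of the indenone is the sole outcome.

Step 8
Reactants: 11 2-Ar-6-(benzyloxy)-5-methoxy-1H-inden-1-one
Product: 13 (2R,3R)-2-Ar-6-(benzyloxy)-3-hydroxy-5-methoxyindan-1-one (2,3-trans), via trans 3-boryl ketone 12 (not isolated)
Conditions: CuCl (5 mol%), NaOtBu (10 mol%), Josiphos (6 mol%, the enantiomer that gives the 3R configuration, see remark), B2pin2, MeOH, THF, rt; then NaBO3·4H2O, THF/pH 7 buffer, 0 °C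
Reagents that add atoms: bis(pinacolato)diboron CC1(C)OB(OC1(C)C)B1OC(C)(C)C(C)(C)O1 (boryl group, kept only in 12); sodium perborate [Na+].[O-]OB=O (hydroxyl oxygen of 13)
Why: Copper-catalysed enantioselective conjugate borylation of a cyclic enone, the chiral bisphosphine choosing the face of C3 (3R); the acidic C2–H of the β-boryl ketone should equilibrate under the alkoxide present to the more stable trans isomer, where no β-elimination is possible, before perborate oxidises the C–B bond with retention.

Step 9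
Reactants: 13 (2R,3R)-2-Ar-6-(benzyloxy)-3-hydroxy-5-methoxyindan-1-one
Product: 14 (2R,3R)-2-Ar-6-(benzyloxy)-3-[(tert-butyldimethylsilyl)oxy]-5-methoxyindan-1-one
Conditions: TBSOTf, 2,6-lutidine, CH2Cl2, −78 °C
Reagents that add atoms: tert-butyldimethylsilyl triflate CC(C)(C)[Si](C)(C)OS(=O)(=O)C(F)(F)F
Why: O-Silylation with a silyl triflate and a hindered weak base at low temperature should cap the alcohol without enolising the ketone or dehydrating the β-hydroxy ketone.

Step 10
Reactants: 14 (2R,3R)-2-Ar-6-(benzyloxy)-3-[(tert-butyldimethylsilyl)oxy]-5-methoxyindan-1-one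
Product: 15 (3R,4R)-3-Ar-7-(benzyloxy)-4-[(tert-butyldimethylsilyl)oxy]-6-methoxychroman-2-one (3,4-trans)
Conditions: mCPBA (2.5 equiv), NaHCO3, CH2Cl2, 0 °C → rt, dark; Na2S2O3 quench, cold work-up, crude lactone used at once
Reagents that add atoms: m-chloroperbenzoic acid OOC(=O)c1cccc(Cl)c1
Why: Baeyer–Villiger oxidation: the peracid adds to the C1 carbonyl to give the Criegee adduct, and the aryl carbon C7a shifts from carbon to the peroxide oxygen as m-chlorobenzoate leaves, so that one oxygen atom is inserted between C7a and C1. The closest known reaction type is the peracid ring expansion of alkoxy-substituted 1-indanones to 3,4-dihydrocoumarins. The six-membered lactone arises not by a cyclisation but by enlargement of the five-membered ketone through this 1,2-shift, the two new bonds being C7a–O and O–C1 (C8a–O1 and O1–C2 of the target). No stereocentre is created; C2 and C3 are neither origin nor terminus of the migration and should keep their trans (R,R) arrangement as long as the medium stays non-basic, which the bicarbonate buffer and the cold work-up are meant to secure. The step needs migration of C7a in preference to the secondary benzylic C2: the methoxy group para to C7a makes the aryl carbon the better carrier of positive charge, while the β-silyloxy substituent lowers the migratory aptitude of C2. The same buffering should keep the silyl ether from β-elimination and limit attack of the peracid on the alkoxyarenes.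

Step 11
Reactants: 15 (3R,4R)-3-Ar-7-(benzyloxy)-4-[(tert-butyldimethylsilyl)oxy]-6-methoxychroman-2-one
Product: 16 5-(benzyloxy)-2-{(1R,2S)-2-Ar-1-[(tert-butyldimethylsilyl)oxy]-3-hydroxypropyl}-4-methoxyphenol
Conditions: DIBAL-H (3 equiv), CH2Cl2, −78 → −40 °C; Rochelle salt
Reagents that add atoms: none
Why: Hydride reduction of an aryl ester (lactone) to phenol and primary alcohol; the non-basic aluminium hydride at low temperature should reduce the reactive lactone before enolisation toward the 3-arylcoumarin or silyl migration can occur.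

Step 12
Reactants: 16 5-(benzyloxy)-2-{(1R,2S)-2-Ar-1-[(tert-butyldimethylsilyl)oxy]-3-hydroxypropyl}-4-methoxyphenol
Product: 17 (3S,4R)-3-Ar-7-(benzyloxy)-4-[(tert-butyldimethylsilyl)oxy]-6-methoxychromane
Conditions: PPh3, DIAD, THF, 0 °C → rt
Reagents that add atoms: none
Why: Intramolecular Mitsunobu etherification (6-exo-tet); the phenol is the acidic partner and the primary alcohol is activated, so O1–C2 closes without touching either stereocentre.

Step 13
Reactants: 17 (3S,4R)-3-Ar-7-(benzyloxy)-4-[(tert-butyldimethylsilyl)oxy]-6-methoxychromane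
Product: 18 (3S,4R)-3-Ar-7-(benzyloxy)-6-methoxychroman-4-ol
Conditions: TBAF, THF, 0 °C → rt
Reagents that add atoms: none
Why: Fluoride-mediated desilylation; all phenols are still benzylated, so no quinone methide can form from the benzylic alcohol under the basic fluoride.

Step 14
Reactants: 18 (3S,4R)-3-Ar-7-(benzyloxy)-6-methoxychroman-4-ol
Product: 19 (3S,4R)-3-(2,5-dihydroxy-3,4-dimethoxyphenyl)-6-methoxychromane-4,7-diol
Conditions: H2 (1 atm), 10% Pd/C, EtOAc, rt, stopped when the third benzyl group is gone; work-up under argon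
Reagents that add atoms: none
Why: Catalytic hydrogenolysis of aryl benzyl ethers, which under neutral conditions should be cleaved faster than the secondary benzylic C4–OH; air is excluded because the product is a hydroquinone.

**Compound list**

1 | 3-(4-hydroxy-3-methoxyphenyl)propanoic acid | COc1cc(CCC(=O)O)ccc1O | starting material
2 | 6-hydroxy-5-methoxy-2,3-dihydro-1H-inden-1-one | COc1cc2c(cc1O)C(=O)CC2 | intermediate
3 | 6-(benzyloxy)-5-methoxy-2,3-dihydro-1H-inden-1-one | COc1cc2c(cc1OCc1ccccc1)C(=O)CC2 | intermediate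
4 | 2,3-dimethoxyphenol | COc1cccc(O)c1OC | starting material
5 | 2,3-dimethoxy-1,4-benzoquinone | COC1=C(OC)C(=O)C=CC1=O | intermediate
6 | 2,3-dimethoxybenzene-1,4-diol | COc1c(O)ccc(O)c1OC | intermediate (not isolated)
7 | 1,4-bis(benzyloxy)-2,3-dimethoxybenzene | COc1c(OCc2ccccc2)ccc(OCc2ccccc2)c1OC | intermediate
8 | 1,4-bis(benzyloxy)-5-bromo-2,3-dimethoxybenzene | COc1c(OC)c(OCc2ccccc2)c(Br)cc1OCc1ccccc1 | intermediate
9 | rac-2-[2,5-bis(benzyloxy)-3,4-dimethoxyphenyl]-6-(benzyloxy)-5-methoxy-2,3-dihydro-1H-inden-1-one | COc1cc2c(cc1OCc1ccccc1)C(=O)C(c1cc(OCc3ccccc3)c(OC)c(OC)c1OCc1ccccc1)C2 | intermediate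
10 | rac-2-[2,5-bis(benzyloxy)-3,4-dimethoxyphenyl]-6-(benzyloxy)-5-methoxy-2-(phenylselanyl)-2,3-dihydro-1H-inden-1-one | COc1cc2c(cc1OCc1ccccc1)C(=O)C([Se]c1ccccc1)(c1cc(OCc3ccccc3)c(OC)c(OC)c1OCc1ccccc1)C2 | intermediate (not isolated)
11 | 2-[2,5-bis(benzyloxy)-3,4-dimethoxyphenyl]-6-(benzyloxy)-5-methoxy-1H-inden-1-one | COc1cc2c(cc1OCc1ccccc1)C(=O)C(c1cc(OCc3ccccc3)c(OC)c(OC)c1OCc1ccccc1)=C2 | intermediate
12 | (2S,3R)-2-[2,5-bis(benzyloxy)-3,4-dimethoxyphenyl]-6-(benzyloxy)-5-methoxy-3-(4,4,5,5-tetramethyl-1,3,2-dioxaborolan-2-yl)-2,3-dihydro-1H-inden-1-one (trans) | COc1cc2c(cc1OCc1ccccc1)C(=O)[C@H](c1cc(OCc3ccccc3)c(OC)c(OC)c1OCc1ccccc1)[C@H]2B1OC(C)(C)C(C)(C)O1 | intermediate (not isolated)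
13 | (2R,3R)-2-[2,5-bis(benzyloxy)-3,4-dimethoxyphenyl]-6-(benzyloxy)-3-hydroxy-5-methoxy-2,3-dihydro-1H-inden-1-one (trans) | COc1cc2c(cc1OCc1ccccc1)C(=O)[C@H](c1cc(OCc3ccccc3)c(OC)c(OC)c1OCc1ccccc1)[C@H]2O | intermediate
14 | (2R,3R)-2-[2,5-bis(benzyloxy)-3,4-dimethoxyphenyl]-6-(benzyloxy)-3-[(tert-butyldimethylsilyl)oxy]-5-methoxy-2,3-dihydro-1H-inden-1-one (trans) | COc1cc2c(cc1OCc1ccccc1)C(=O)[C@H](c1cc(OCc3ccccc3)c(OC)c(OC)c1OCc1ccccc1)[C@H]2O[Si](C)(C)C(C)(C)C | intermediate
15 | (3R,4R)-7-(benzyloxy)-3-[2,5-bis(benzyloxy)-3,4-dimethoxyphenyl]-4-[(tert-butyldimethylsilyl)oxy]-6-methoxychroman-2-one (trans) | COc1cc2c(cc1OCc1ccccc1)OC(=O)[C@H](c1cc(OCc3ccccc3)c(OC)c(OC)c1OCc1ccccc1)[C@H]2O[Si](C)(C)C(C)(C)C | intermediate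
16 | 5-(benzyloxy)-2-{(1R,2S)-2-[2,5-bis(benzyloxy)-3,4-dimethoxyphenyl]-1-[(tert-butyldimethylsilyl)oxy]-3-hydroxypropyl}-4-methoxyphenol | COc1cc([C@H](O[Si](C)(C)C(C)(C)C)[C@H](CO)c2cc(OCc3ccccc3)c(OC)c(OC)c2OCc2ccccc2)c(O)cc1OCc1ccccc1 | intermediate
17 | (3S,4R)-7-(benzyloxy)-3-[2,5-bis(benzyloxy)-3,4-dimethoxyphenyl]-4-[(tert-butyldimethylsilyl)oxy]-6-methoxychromane (trans) | COc1cc2c(cc1OCc1ccccc1)OC[C@H](c1cc(OCc3ccccc3)c(OC)c(OC)c1OCc1ccccc1)[C@H]2O[Si](C)(C)C(C)(C)C | intermediate
18 | (3S,4R)-7-(benzyloxy)-3-[2,5-bis(benzyloxy)-3,4-dimethoxyphenyl]-6-methoxychroman-4-ol (trans) | COc1cc2c(cc1OCc1ccccc1)OC[C@H](c1cc(OCc3ccccc3)c(OC)c(OC)c1OCc1ccccc1)[C@H]2O | intermediate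
19 | (3S,4R)-3-(2,5-dihydroxy-3,4-dimethoxyphenyl)-6-methoxychromane-4,7-diol (trans) | COc1cc2c(cc1O)OC[C@H](c1cc(O)c(OC)c(OC)c1O)[C@H]2O | target

**Step count**

Total: 14 steps. Longest linear sequence: 12 steps (steps 3–14, from 4); the ring A branch (steps 1–2, from 1) joins at step 6.

**Steps most likely to fail**

1. Step 10 (ring expansion). What may go wrong: migration of the secondary benzylic C2 in competition with the aryl carbon, loss of silanol from the lactone by β-elimination, or attack of the peracid on the alkoxyarenes if carbonyl addition is slow. Fallback, setting out from 3 and 8 and coming back at 18: the oxygen would be inserted into ketone 3 itself, where the aryl carbon competes only with a primary CH2 (mCPBA, cat. TFA, CH2Cl2), to give 7-(benzyloxy)-6-methoxychroman-2-one F1. DDQ in hot dioxane would dehydrogenate it to 7-(benzyloxy)-6-methoxycoumarin F2, and NBS would brominate C3 to give 7-(benzyloxy)-3-bromo-6-methoxycoumarin F3. Bromide 8 would be converted into the aryl pinacol boronate F4 (B2pin2, Pd(dppf)Cl2, KOAc) and joined to F3 by Suzuki–Miyaura coupling to give the 3-arylcoumarin F5. DIBAL-H would open F5 to the (Z)-allylic alcohol phenol F6, and Mitsunobu closure would give the isoflav-3-ene F7. Hydroboration of F7 with monoisopinocampheylborane and perborate oxidation, a syn addition with boron at the less substituted C4, would give the trans alcohol 18; the absolute configuration would then rest on the chiral borane.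

2. Step 8 (borylation–oxidation). What may go wrong: insufficient facial discrimination by the copper catalyst on the α-aryl indenone, or dehydration of the β-hydroxy ketone during C–B oxidation. Fallback, setting out from 11 and coming back at 13: an achiral copper catalyst (CuCl, Xantphos, NaOtBu, B2pin2, MeOH) would give the racemic trans boronate, that is 12 together with its enantiomer, the (2R,3S)-3-boryl ketone F8. Perborate would then give the racemic alcohol, 13 together with the (2S,3S)-hydroxy ketone F9. A lipase (Amano PS or CAL-B, vinyl acetate, MTBE), screened so that the unwanted antipode reacts fast, would convert F9 into the (2S,3S)-3-acetoxy ketone F10 and leave 13 to be separated by chromatography.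

3. Step 14 (hydrogenolysis). What may go wrong: hydrogenolysis of the benzylic C4–O bond along with the three benzyl ethers. Fallback, setting out from 17 and coming back at 19: the order of the two deprotections would be inverted. Hydrogenolysis of 17 (H2, Pd/C, EtOAc), in which the benzylic oxygen is still masked by the bulky silyl group, would give the (3S,4R)-4-silyloxy triphenol F11. Buffered fluoride (Et3N·3HF, MeCN, rt, argon) would then free the C4 hydroxyl to give 19.

**Further compounds**

F1 | step 10 | 7-(benzyloxy)-6-methoxychroman-2-one | COc1cc2CCC(=O)Oc2cc1OCc1ccccc1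
F2 | step 10 | 7-(benzyloxy)-6-methoxy-2H-chromen-2-one | COc1cc2C=CC(=O)Oc2cc1OCc1ccccc1
F3 | step 10 | 7-(benzyloxy)-3-bromo-6-methoxy-2H-chromen-2-one | COc1cc2C=C(Br)C(=O)Oc2cc1OCc1ccccc1
F4 | step 10 | 2-[2,5-bis(benzyloxy)-3,4-dimethoxyphenyl]-4,4,5,5-tetramethyl-1,3,2-dioxaborolane | COc1c(OC)c(OCc2ccccc2)c(B2OC(C)(C)C(C)(C)O2)cc1OCc1ccccc1
F5 | step 10 | 7-(benzyloxy)-3-[2,5-bis(benzyloxy)-3,4-dimethoxyphenyl]-6-methoxy-2H-chromen-2-one | COc1cc2C=C(c3cc(OCc4ccccc4)c(OC)c(OC)c3OCc3ccccc3)C(=O)Oc2cc1OCc1ccccc1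
F6 | step 10 | (Z)-2-[2,5-bis(benzyloxy)-3,4-dimethoxyphenyl]-3-[4-(benzyloxy)-2-hydroxy-5-methoxyphenyl]prop-2-en-1-ol | COc1cc(/C=C(\CO)c2cc(OCc3ccccc3)c(OC)c(OC)c2OCc2ccccc2)c(O)cc1OCc1ccccc1
F7 | step 10 | 7-(benzyloxy)-3-[2,5-bis(benzyloxy)-3,4-dimethoxyphenyl]-6-methoxy-2H-chromene | COc1cc2C=C(c3cc(OCc4ccccc4)c(OC)c(OC)c3OCc3ccccc3)COc2cc1OCc1ccccc1
F8 | step 8 | (2R,3S)-2-[2,5-bis(benzyloxy)-3,4-dimethoxyphenyl]-6-(benzyloxy)-5-methoxy-3-(4,4,5,5-tetramethyl-1,3,2-dioxaborolan-2-yl)-2,3-dihydro-1H-inden-1-one | COc1cc2c(cc1OCc1ccccc1)C(=O)[C@@H](c1cc(OCc3ccccc3)c(OC)c(OC)c1OCc1ccccc1)[C@@H]2B1OC(C)(C)C(C)(C)O1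
F9 | step 8 | (2S,3S)-2-[2,5-bis(benzyloxy)-3,4-dimethoxyphenyl]-6-(benzyloxy)-3-hydroxy-5-methoxy-2,3-dihydro-1H-inden-1-one | COc1cc2c(cc1OCc1ccccc1)C(=O)[C@@H](c1cc(OCc3ccccc3)c(OC)c(OC)c1OCc1ccccc1)[C@@H]2O
F10 | step 8 | (1S,2S)-2-[2,5-bis(benzyloxy)-3,4-dimethoxyphenyl]-5-(benzyloxy)-6-methoxy-3-oxo-2,3-dihydro-1H-inden-1-yl acetate | COc1cc2c(cc1OCc1ccccc1)C(=O)[C@@H](c1cc(OCc3ccccc3)c(OC)c(OC)c1OCc1ccccc1)[C@@H]2OC(C)=O
F11 | step 14 | (3S,4R)-4-[(tert-butyldimethylsilyl)oxy]-3-(2,5-dihydroxy-3,4-dimethoxyphenyl)-6-methoxychroman-7-ol | COc1cc2c(cc1O)OC[C@H](c1cc(O)c(OC)c(OC)c1O)[C@H]2O[Si](C)(C)C(C)(C)C
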